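## Structural features

6,8-Diprenylnaringenin is a flavanone. A fully substituted phloroglucinol-type benzene (ring A) is fused through C4a–C8a to a dihydropyranone (ring C: O1, C2, C3, C4=O), and C2 carries a 4-hydroxyphenyl group (ring B). Ring A bears oxygen on C5, C7 and C8a and carbon on the three positions between them: the ketone carbon C4 on C4a and a 3-methylbut-2-enyl chain on each of C6 and C8. C2 is the only stereocentre, (S), with no stereogenic neighbour. It is benzylic, carries the ring oxygen and lies β to the ketone, so it is lost by retro-oxa-Michael opening to the 2'-hydroxychalcone under base or heat, and by benzylic ionisation when the 4'-oxygen is electron-rich. The two trisubstituted alkenes are the other fragile elements: they do not survive electrophilic halogen, peracids or hydrogenation, and strong acid adds the neighbouring C5 and C7 phenols across them to give chromans. The real difficulty is to assemble a hexasubstituted ring A with the right pattern and to bring in C2 as one enantiomer without passing through the chalcone, which closes without facial control. The feature used here is that C4a holds the ketone carbon C4 and its ortho neighbour C8a holds the ether oxygen O1: the atoms O1–C2–C3–C4(=O) are those of a 4-aryl β-lactone, and C4a–C8a is an aryne inserted into its acyl–oxygen bond, with the C5 oxygen next to C4a deciding the orientation.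

## Logic of the disconnections

26 to 25. The O–C bonds of the two acetals on O5 and O7 and of the aryl ester on O4' are cut last. The phenols must be masked through metalation, aryne and lactone chemistry, and both kinds of group fall to methanolic acid in one operation. The gain is that 25 has no free phenol beside a prenyl group and no acidic O–H. The demand is an acidic, not basic, unmasking that is mild enough for the alkenes and for C2.

25 to 18 and 22. O1–C8a and C4–C4a are cut. These bonds join an ether oxygen and a ketone carbon to adjacent arene carbons, which is the pattern left by σ-insertion of 23 into an acyl–oxygen bond. The four atoms removed form a strained lactone that already holds C2. The tricycle falls into 18, a hexasubstituted benzene without a stereocentre, and the small chiral piece 22, joined convergently. The forward step must put oxygen on C8a and not C4a, must not break the C2–O bond, and must unmask 23 faster than fluoride destroys 22.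

22 to 19 and 20. The bond between the methylene and the carbinol carbon and the acyl–oxygen bond are cut, a [2+2] retron that leads to 19 and to 21, which is made from 20. One catalytic step then sets C2. The acetoxy group keeps the aldehyde electrophilic and the lactone resistant to benzylic ionisation. The demand is facial control by a chiral catalyst.

18 to 16 (through 17). The S–O bond of the triflate is cut and the C8a oxygen is traced to a monoalkyl carbamate. This oxygen has to be the strongest directing group on the ring until the last moment and a leaving group only afterwards, because a triflate tolerates no organolithium. The carbamate must therefore leave without acid, fluoride or hard nucleophiles, which would touch the C–Si bond, the acetals or the alkenes.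

16 to 9 and 4 (through 12). C8–CH2 and C4a–Si are cut in one operation. Both carbons lie between the carbamate oxygen and an acetal oxygen, so each is reached by directed deprotonation. This avoids electrophilic halogen, which the alkenes would not survive, and low-yielding phenoxide C-alkylation. Silicon goes in first and the prenyl group second, so that no carbamate with an ortho prenyl group (an acidic benzylic–allylic CH2 open to lateral metalation) ever meets an alkyllithium. The two metalations share one flask because the N-silyl mask that the first one needs is still in place in 12, and an aqueous work-up between them would only remove it. The demands are exact stoichiometry of the silyl chloride, coupling at the primary end of the allyl unit, and trapping of the second aryllithium before the carbamoyl group can migrate.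

9 to 8 to 7. The carbamate O–C(=O) bond and then an O–Si bond are cut. The C8a oxygen must be non-directing and bulky while C6 is functionalised, and directing afterwards. Two simple functional-group steps are the price for unambiguous regiochemistry.

7 to 3 and 4. C6–CH2 is cut. With the third oxygen under a bulky silyl group, the carbon between the two acetal oxygens is the only site of lithiation. The forward step needs SN2 coupling of the allyl bromide.

3 to 1. Three O–protecting-group bonds are cut. 1 is desymmetrised by one silyl and two acetal groups in a single flask. The step is statistical, so it stands first, where material is cheapest.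

## Other disconnections considered

Alternative 1: The cut is at the two aryl–CH2 bonds, C6–C1'' and C8–C1'', on a finished flavanone. Forward, (S)-naringenin A4 is silylated on O7 and O4' and iodinated at C6 and C8 to the diiodide A2. Pd(PPh3)4 (zerovalent palladium) then couples both C–I bonds with tributyl(3-methylbut-2-enyl)stannane A3 in a double Stille reaction to give the bis-silyl ether A1, and fluoride frees the phenols.
- In favour: skeleton and stereocentre are bought, no ring is built, the prenyl groups arrive last so nothing upstream must tolerate them, and the count is four to five steps.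
- Against: the stereocentre is only as good as the purchased flavanone and its survival. A 5-hydroxyflavanone opens to the chalcone under base and heat, and silylation, a hot coupling and fluoride desilylation all offer that path.
- Against: each iodide is flanked by two oxygen substituents, so two oxidative additions and two transmetalations must occur at very hindered carbons, with hydrodeiodination as the usual escape.
- Against: allylstannanes can transfer with allylic transposition, so the branched 1,1-dimethylallyl isomer is a real risk at either site. A silyl ether on O7 between two iodides is also hard to install and easy to lose.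
- Comparison: in step economy Alternative 1 is clearly better than the chosen plan. In mechanistic precedent it is also better, since every step is a known reaction type. On structure the chosen plan is stronger: the configuration comes from a catalytic step whose enantiomeric purity can be checked at the stage of 22, C2 is never exposed to base, and both prenyl groups are fixed as linear by SN2 coupling of arylcopper reagents.

Alternative 2: Ring A is cut into three two-carbon pieces by breaking C4a–C8a, C5–C6 and C7–C8, which leaves the alkyne pairs C8≡C8a, C4a≡C5 and C6≡C7. Forward, the diyne A6 has an alkynyl ether (O1–C8a≡C8–prenyl) and an alkoxy ynone (C4(=O)–C4a≡C5–O) tethered through O1–C2–C3–C4. It is combined with the siloxyalkyne A7 under [Rh(cod)2]BF4 and BINAP (monovalent rhodium) in a (2+2+2) cycloaddition that closes rings A and C at once and gives A5.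
- In favour: three C–C bonds and two rings form in one step. Every ring-A substituent already sits on an alkyne carbon, so no substitution on a crowded arene is needed and the three oxygens are born differentiated. C2 is a simple carbinol ether set early.
- Against: A6 contains a secondary benzylic 1-alkynyl ether, a class that is hard to make at such an oxygen and that fragments thermally by retro-ene loss of a ketene when a β-hydrogen is present (here on C3). It also contains an alkoxy ynone that is a very electrophilic, hydrolytically labile push–pull system.
- Against: the orientation of A7 on the rhodacycle (C6 to C5 and C7 to C8, not the reverse) has no strong bias, because both termini of the metallacycle are substituted. The skipped ene–yne units can divert the metal into cycloisomerisation. The chiral ligand has nothing to control and only creates a matched/mismatched question.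
- Comparison: in bond-forming power Alternative 2 is better than the chosen plan (two rings and three bonds against one ring and two bonds). It also avoids the statistical desymmetrisation of 1, which is a further point in its favour. Mechanistically the two are about equal, since each asks a known reaction class to accept an unproven substrate type. In stability of the components the chosen plan is better: 18 and 22 can be purified and stored, A6 probably cannot. In step count the alternative offers no gain.

Alternative 3: Ring A is again built last, on a preformed ring C; the cuts are C8–C8a, C5–C6, C7–C8 and C4a–C5. Forward, the diazoketone A9 is an (S)-2-aryl-2,3-dihydropyran-4-one whose C8a carries the acyl group C5(=O)–C8(=N2)–prenyl. Irradiation triggers a Wolff rearrangement in which C8a migrates to C8. The vinylketene adds the siloxyalkyne A7 (C5–C6, C7–C8), and the cyclobutenone opens and recloses by 6π electrocyclisation (C4a–C5) to the 5-phenol A8, a Danheiser benzannulation.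
- In favour: the reaction class is established for diazoketones and siloxyalkynes. The polarity of ketene and alkyne places the oxygens and both prenyl groups without any directing group. The C5 hydroxyl is born free, so one protecting group fewer is needed. The dihydropyranone with its stereocentre is the product of a catalytic asymmetric hetero-Diels–Alder reaction.
- Against: a diazoketone with an alkyl group on the diazo carbon is prone to 1,2-hydrogen shift to the enone in competition with the Wolff shift. The carbene or the excited enone can engage the prenyl alkenes (cyclopropanation, [2+2] photocycloaddition).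
- Against: the migrating carbon is the electron-poor β-carbon of a vinylogous ester. The diazo group must be installed beside a second enolisable ketone. The final desilylation needs basic fluoride on the finished flavanone.
- Comparison: in mechanistic precedent Alternative 3 is better than the chosen plan, because its key step is a demonstrated reaction type. In protecting-group economy at C5 it is slightly better. In step count the two are about equal. The chosen plan is preferred on structural grounds: it never irradiates a molecule holding an enone and two alkenes, its components are thermally robust, and the one selectivity it must win, the direction of addition to a 3-alkoxyaryne, has a strong and predictable bias.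

Key step: step 8

Remark: the structures of 18, 22 and 25 agree with each other and with 26 atom by atom, so none needs correcting. The descriptor stays (S) from 22 to 26 because the priority order O > aryl > CH2 > H at the carbinol carbon is the same in the four- and the six-membered ring.

Assumption: 4-acetoxybenzaldehyde 19 is a catalogue compound and is used as bought.

Assumption: the quinidine-derived catalyst is taken to deliver the (S)-lactone, by analogy with the usual sense of cinchona-catalysed ketene additions to aldehydes. If the sense proves opposite, the quinine-derived pseudo-enantiomer is used.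

Step 1
Reactants: 1 phloroglucinol
Product: 3 [3,5-bis(methoxymethoxy)phenoxy]triisopropylsilane, via monosilyl ether 2 (not isolated)
Conditions: TIPSCl (1.0 equiv), i-Pr2NEt, DMAP (cat.), DMF, 0 °C to rt; then MOMCl (3 equiv), i-Pr2NEt, 0 °C to rt
Reagents that add atoms: chlorotriisopropylsilane, CC(C)[Si](Cl)(C(C)C)C(C)C; chloromethyl methyl ether, COCCl
Why: O-silylation with one equivalent followed by exhaustive Williamson-type O-alkylation marks the future C8a oxygen with a bulky, non-coordinating group and gives the other two oxygens the acetals that later direct metalation; the statistical by-products (tris-acetal, bis-silyl ether) differ in polarity and are removed by chromatography.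

Step 2
Reactants: 3 [3,5-bis(methoxymethoxy)phenoxy]triisopropylsilane; 4 prenyl bromide
Product: 7 [3,5-bis(methoxymethoxy)-4-(3-methylbut-2-en-1-yl)phenoxy]triisopropylsilane, via aryllithium 5 (not isolated), via arylcopper 6 (not isolated)
Conditions: n-BuLi, THF, 0 °C; CuBr·SMe2, −78 °C; then 4, −78 °C to rt
Reagents that add atoms: none
Why: Directed ortho-metalation: the two acetal oxygens cooperate to direct lithiation to the carbon between them while the silyl ether neither coordinates nor leaves room beside itself; transmetalation to copper makes the allylation an SN2 coupling at the primary carbon, so the linear prenyl group results.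

Step 3
Reactants: 7 [3,5-bis(methoxymethoxy)-4-(3-methylbut-2-en-1-yl)phenoxy]triisopropylsilane
Product: 8 3,5-bis(methoxymethoxy)-4-(3-methylbut-2-en-1-yl)phenol
Conditions: TBAF, THF, 0 °C; aq. NH4Cl
Reagents that add atoms: none
Why: Fluoride desilylation driven by the Si–F bond; acetals and the alkene are inert to fluoride, and the symmetric phenol formed has two equivalent ortho positions.

Step 4
Reactants: 8 3,5-bis(methoxymethoxy)-4-(3-methylbut-2-en-1-yl)phenol
Product: 9 3,5-bis(methoxymethoxy)-4-(3-methylbut-2-en-1-yl)phenyl N-isopropylcarbamate
Conditions: i-PrNCO, Et3N (cat.), CH2Cl2, rt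
Reagents that add atoms: isopropyl isocyanate, CC(C)N=C=O
Why: Base-catalysed addition of a phenol to an isocyanate; the N–H carbamate becomes a strong ortho-directing group once N-silylated and can later be removed by E1cB elimination without acid or hard nucleophiles.

Step 5
Reactants: 9 3,5-bis(methoxymethoxy)-4-(3-methylbut-2-en-1-yl)phenyl N-isopropylcarbamate; 4 prenyl bromide
Product: 16 3,5-bis(methoxymethoxy)-2,4-bis(3-methylbut-2-en-1-yl)-6-(trimethylsilyl)phenyl N-isopropylcarbamate, via N-silyl carbamate 10 (not isolated), via first aryllithium 11 (not isolated), via C-silyl N-silyl carbamate 12 (not isolated), via second aryllithium 13 (not isolated), via arylcopper 14 (not isolated), via diprenyl N-silyl carbamate 15 (not isolated)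
Conditions: TMSOTf, TMEDA, Et2O, 0 °C to rt; n-BuLi, TMEDA, −78 °C; TMSCl (1.0 equiv), −78 to −20 °C; n-BuLi, −78 °C; CuBr·SMe2, −78 °C; 4, −78 °C to rt; aq. NaHCO3
Reagents that add atoms: chlorotrimethylsilane, C[Si](C)(C)Cl
Why: Two carbamate-directed ortho-metalations in one flask after in situ N-silylation: the first lithiation goes to one of the two equivalent carbons flanked by carbamate and acetal and one equivalent of TMSCl places silicon at the future C4a; the N–Si mask is still in place in 12, so a second portion of n-BuLi lithiates the only ring C–H left, and transmetalation to copper at −78 °C forestalls carbamoyl migration and gives SN2 allylation. The N–Si bond is hydrolysed only on the final work-up, no electrophilic halogen is used, and because this prenyl group enters last no ortho-prenyl carbamate ever meets an alkyllithium.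

Step 6
Reactants: 16 3,5-bis(methoxymethoxy)-2,4-bis(3-methylbut-2-en-1-yl)-6-(trimethylsilyl)phenyl N-isopropylcarbamate
Product: 18 3,5-bis(methoxymethoxy)-2,4-bis(3-methylbut-2-en-1-yl)-6-(trimethylsilyl)phenyl trifluoromethanesulfonate, via phenol 17 (not isolated)
Conditions: DBU, Et2NH, MeCN, 40 °C; then PhNTf2, rt
Reagents that add atoms: N-phenylbis(trifluoromethanesulfonimide), O=S(=O)(N(c1ccccc1)S(=O)(=O)C(F)(F)F)C(F)(F)F
Why: E1cB cleavage of the N-monoalkyl carbamate (N-deprotonation, loss of isopropyl isocyanate, capture by diethylamine as a urea) is insensitive to the two flanking groups and uses no acid or fluoride, so the C–Si bond, the acetals and the alkenes survive; the phenoxide is sulfonylated in the same flask to the ortho-silylaryl triflate.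

Step 7
Reactants: 19 4-acetoxybenzaldehyde; 20 acetyl chloride
Product: 22 (S)-4-(4-acetoxyphenyl)oxetan-2-one, via ketene 21 (not isolated)
Conditions: O-trimethylsilylquinidine (10 mol %), LiClO4, i-Pr2NEt, CH2Cl2/Et2O, −78 °C
Reagents that add atoms: none
Why: Cinchona-alkaloid-catalysed acyl halide–aldehyde cyclocondensation (formal [2+2] of ketene and aldehyde): the amine base makes ketene from 20, the alkaloid turns it into a chiral ammonium enolate that adds to the lithium-activated aldehyde through a closed transition structure and then lactonises, so the catalyst's shielded face sets the (S) carbinol centre; the acetoxy group keeps the aldehyde electrophilic and the lactone resistant to benzylic ionisation.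

Step 8
Reactants: 18 3,5-bis(methoxymethoxy)-2,4-bis(3-methylbut-2-en-1-yl)-6-(trimethylsilyl)phenyl trifluoromethanesulfonate; 22 (S)-4-(4-acetoxyphenyl)oxetan-2-one
Product: 25 (S)-6,8-diprenylnaringenin 4'-acetate 5,7-bis(methoxymethyl) ether, via aryne 23 (not isolated), via zwitterion 24 (not isolated)
Conditions: CsF, MeCN/toluene, 25 °C, 22 in excess
Reagents that add atoms: none
Why: Proposed new method: fluoride removes the silyl group of 18 and triflate leaves to give aryne 23; the ring oxygen of 22 adds to C8a and the zwitterion 24 passes its acyl group from the oxonium oxygen to the carbanion at C4a through a four-membered transition structure, which forms O1–C8a and C4–C4a. The closest known reaction types are aryne σ-insertion into the acyl–nitrogen bond of amides and ureas and into the C–C bond of β-dicarbonyl compounds, and the oxygen-to-carbon acyl shift that follows addition of carboxylic acids to arynes; insertion into the acyl–oxygen bond of a lactone is not among them. Ring C is closed by ring expansion of the four-membered lactone by two atoms (4-exo-trig addition of the aryl anion to the acyl carbon with loss of the oxonium leaving group), not by cyclisation of an open chain, and release of β-lactone strain drives it. No stereocentre is formed: C2 comes from 22, none of its four bonds is broken, and the (S) configuration is carried over unchanged. The step needs oxygen on C8a and the acyl group on C4a; the inductive and distortion effect of the C5 acetal oxygen makes C8a the electrophilic aryne carbon and stabilises the carbanion at C4a, and this bias is expected to outweigh the steric preference set by the C8 prenyl group. It also needs attack by the ring oxygen and not the carbonyl oxygen, which is the less certain point; the acyl-oxonium of 24 is so activated that acyl transfer should outrun protonation of the aryl anion. Slow aryne release from sparingly soluble CsF, a solvent mixture poor in acidic C–H bonds and an excess of 22 are chosen to suppress ene reaction of 23 with prenyl groups and fluoride- or base-induced opening of 22.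

Step 9
Reactants: 25 (S)-6,8-diprenylnaringenin 4'-acetate 5,7-bis(methoxymethyl) ether
Product: 26 (S)-6,8-diprenylnaringenin
Conditions: HCl (1 M), MeOH, 40 °C
Reagents that add atoms: none
Why: Acid-catalysed acetal exchange removes both methoxymethyl groups (the one on the chelated C5 oxygen first) and acid-catalysed transesterification removes the aryl acetate; no base is present, so C2 cannot epimerise through the chalcone, and dilute acid at low temperature is chosen to keep the phenols from adding to the prenyl alkenes.

Compound list

1 | phloroglucinol (benzene-1,3,5-triol) | Oc1cc(O)cc(O)c1 | starting material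
2 | 5-(triisopropylsilyloxy)benzene-1,3-diol | CC(C)[Si](Oc1cc(O)cc(O)c1)(C(C)C)C(C)C | intermediate (not isolated)
3 | [3,5-bis(methoxymethoxy)phenoxy]triisopropylsilane | COCOc1cc(OCOC)cc(O[Si](C(C)C)(C(C)C)C(C)C)c1 | intermediate
4 | prenyl bromide (1-bromo-3-methylbut-2-ene) | CC(C)=CCBr | starting material
5 | [2,6-bis(methoxymethoxy)-4-(triisopropylsilyloxy)phenyl]lithium | [Li]c1c(OCOC)cc(O[Si](C(C)C)(C(C)C)C(C)C)cc1OCOC | intermediate (not isolated)
6 | [2,6-bis(methoxymethoxy)-4-(triisopropylsilyloxy)phenyl]copper | [Cu]c1c(OCOC)cc(O[Si](C(C)C)(C(C)C)C(C)C)cc1OCOC | intermediate (not isolated)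
7 | [3,5-bis(methoxymethoxy)-4-(3-methylbut-2-en-1-yl)phenoxy]triisopropylsilane | CC(C)=CCc1c(OCOC)cc(O[Si](C(C)C)(C(C)C)C(C)C)cc1OCOC | intermediate
8 | 3,5-bis(methoxymethoxy)-4-(3-methylbut-2-en-1-yl)phenol | CC(C)=CCc1c(OCOC)cc(O)cc1OCOC | intermediate
9 | 3,5-bis(methoxymethoxy)-4-(3-methylbut-2-en-1-yl)phenyl N-isopropylcarbamate | CC(C)=CCc1c(OCOC)cc(OC(=O)NC(C)C)cc1OCOC | intermediate
10 | 3,5-bis(methoxymethoxy)-4-(3-methylbut-2-en-1-yl)phenyl N-isopropyl-N-(trimethylsilyl)carbamate | CC(C)=CCc1c(OCOC)cc(OC(=O)N(C(C)C)[Si](C)(C)C)cc1OCOC | intermediate (not isolated)
11 | 2-lithio derivative of 10 (lithium between carbamate and acetal) | CC(C)=CCc1c(OCOC)cc(OC(=O)N(C(C)C)[Si](C)(C)C)c([Li])c1OCOC | intermediate (not isolated)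
12 | 3,5-bis(methoxymethoxy)-4-(3-methylbut-2-en-1-yl)-2-(trimethylsilyl)phenyl N-isopropyl-N-(trimethylsilyl)carbamate | CC(C)=CCc1c(OCOC)cc(OC(=O)N(C(C)C)[Si](C)(C)C)c([Si](C)(C)C)c1OCOC | intermediate (not isolated)
13 | 6-lithio derivative of 12 (lithium between carbamate and the second acetal) | CC(C)=CCc1c(OCOC)c([Li])c(OC(=O)N(C(C)C)[Si](C)(C)C)c([Si](C)(C)C)c1OCOC | intermediate (not isolated)
14 | 6-cuprio derivative of 12 | CC(C)=CCc1c(OCOC)c([Cu])c(OC(=O)N(C(C)C)[Si](C)(C)C)c([Si](C)(C)C)c1OCOC | intermediate (not isolated)
15 | 3,5-bis(methoxymethoxy)-2,4-bis(3-methylbut-2-en-1-yl)-6-(trimethylsilyl)phenyl N-isopropyl-N-(trimethylsilyl)carbamate | CC(C)=CCc1c(OCOC)c(CC=C(C)C)c(OC(=O)N(C(C)C)[Si](C)(C)C)c([Si](C)(C)C)c1OCOC | intermediate (not isolated)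
16 | 3,5-bis(methoxymethoxy)-2,4-bis(3-methylbut-2-en-1-yl)-6-(trimethylsilyl)phenyl N-isopropylcarbamate | CC(C)=CCc1c(OCOC)c(CC=C(C)C)c(OC(=O)NC(C)C)c([Si](C)(C)C)c1OCOC | intermediate
17 | 3,5-bis(methoxymethoxy)-2,4-bis(3-methylbut-2-en-1-yl)-6-(trimethylsilyl)phenol | CC(C)=CCc1c(OCOC)c(CC=C(C)C)c(O)c([Si](C)(C)C)c1OCOC | intermediate (not isolated)
18 | 3,5-bis(methoxymethoxy)-2,4-bis(3-methylbut-2-en-1-yl)-6-(trimethylsilyl)phenyl trifluoromethanesulfonate | CC(C)=CCc1c(OCOC)c(CC=C(C)C)c(OS(=O)(=O)C(F)(F)F)c([Si](C)(C)C)c1OCOC | intermediate
19 | 4-acetoxybenzaldehyde (4-formylphenyl acetate) | CC(=O)Oc1ccc(C=O)cc1 | starting material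
20 | acetyl chloride | CC(Cl)=O | starting material
21 | ketene | C=C=O | intermediate (not isolated)
22 | (S)-4-(4-acetoxyphenyl)oxetan-2-one | O=C1C[C@@H](c2ccc(OC(C)=O)cc2)O1 | intermediate
23 | 3,5-bis(methoxymethoxy)-4,6-bis(3-methylbut-2-en-1-yl)-1,2-didehydrobenzene (aryne; C1 = C8a, C2 = C4a) | C1#CC(OCOC)=C(CC=C(C)C)C(OCOC)=C1CC=C(C)C | intermediate (not isolated)
24 | zwitterion: (S)-lactone O-arylated on the ring oxygen at C8a, carbanion at C4a | O=C1C[C@@H](c2ccc(OC(C)=O)cc2)[O+]1c1c(CC=C(C)C)c(OCOC)c(CC=C(C)C)c(OCOC)[c-]1 | intermediate (not isolated)
25 | (S)-6,8-diprenylnaringenin 4'-acetate 5,7-bis(methoxymethyl) ether | CC(C)=CCc1c(OCOC)c(CC=C(C)C)c2c(c1OCOC)C(=O)C[C@@H](c1ccc(OC(C)=O)cc1)O2 | intermediate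
26 | (S)-6,8-diprenylnaringenin | CC(C)=CCc1c(O)c(CC=C(C)C)c2c(c1O)C(=O)C[C@@H](c1ccc(O)cc1)O2 | target

Total step count: 9. Longest linear sequence: 8 steps (steps 1 to 6, then 8 and 9); the lactone 22 is made in one step (step 7) and joins at step 8.

Steps least certain to work

Step 8 (key step, the one step beyond known chemistry). The most likely failure is reaction of the lactone through its carbonyl oxygen instead of its ring oxygen. Equally likely is β-elimination of the lactone by fluoride or by anionic by-products to the cinnamate, which then undergoes its own aryne insertion and closes by an oxa-Michael addition without facial control. Either path costs material and, worse, erodes the enantiomeric purity of 25. Fluoride opening of 22, cleavage of the aryl acetate and protonation of the aryl anion are further leaks. The fallback uses known chemistry only, sets out from 18 and returns at 25. Aryne generation with CsF in the presence of acetic acid, the known insertion of arynes into the C–O bond of carboxylic acids with the same orientation, should give 1-[2-hydroxy-4,6-bis(methoxymethoxy)-3,5-bis(3-methylbut-2-en-1-yl)phenyl]ethanone F1. Condensation with N,N-dimethylformamide dimethyl acetal gives the enaminone (E)-3-(dimethylamino)-1-[2-hydroxy-4,6-bis(methoxymethoxy)-3,5-bis(3-methylbut-2-en-1-yl)phenyl]prop-2-en-1-one F2. A trace of acid closes it to 5,7-bis(methoxymethoxy)-6,8-bis(3-methylbut-2-en-1-yl)-4H-chromen-4-one F3. Asymmetric conjugate addition of (4-acetoxyphenyl)boronic acid under Pd(OCOCF3)2 (divalent palladium) with a chiral pyridine–oxazoline ligand, a known way from chromones to flavanones, then gives 25 with C2 set by the ligand antipode.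

Step 7. What may go wrong is low turnover and insufficient facial selectivity with an aromatic aldehyde, together with thermal decarboxylation of the 4-aryl lactone during purification. The fallback sets out from 19 and returns at 22. SnCl2-catalysed Roskamp homologation with benzyl diazoacetate gives benzyl 3-(4-acetoxyphenyl)-3-oxopropanoate F4. Noyori hydrogenation with RuCl2[(R)-binap] (divalent ruthenium; ligand antipode chosen for the (S) alcohol) gives benzyl (S)-3-(4-acetoxyphenyl)-3-hydroxypropanoate F5. Hydrogenolysis of the benzyl ester over Pd/C gives (S)-3-(4-acetoxyphenyl)-3-hydroxypropanoic acid F6. Carboxyl activation with benzenesulfonyl chloride in pyridine at 0 °C closes the lactone with retention at the carbinol carbon.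

Step 5. What may go wrong is transfer of the silyl triflate to the acetal oxygens (loss of a methoxymethyl group) in competition with N-silylation, or incomplete N-masking, after which the base expels isopropyl isocyanate instead of lithiating the ring. Because two metalations share one flask, a second C-silylation by surplus silyl chloride, consumption of the second portion of n-BuLi by that surplus, and warming of the second aryllithium before transmetalation with migration of the carbamoyl group to carbon are further risks. The fallback sets out from 8 and returns at 17, which is then triflated as in the second half of step 6; it uses a carbamate that needs no N-protection and isolates after each metalation. Diethylcarbamoyl chloride and NaH give 3,5-bis(methoxymethoxy)-4-(3-methylbut-2-en-1-yl)phenyl N,N-diethylcarbamate F7. s-BuLi/TMEDA at −78 °C and TMSCl give 3,5-bis(methoxymethoxy)-4-(3-methylbut-2-en-1-yl)-2-(trimethylsilyl)phenyl N,N-diethylcarbamate F8. A second s-BuLi/TMEDA metalation, CuBr·SMe2 and 4 give 3,5-bis(methoxymethoxy)-2,4-bis(3-methylbut-2-en-1-yl)-6-(trimethylsilyl)phenyl N,N-diethylcarbamate F9. LiAlH4 in THF cleaves the carbamate reductively to 17.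

Step 2. What may go wrong is coupling of the arylcopper at the tertiary end of the allyl unit (allylic transposition to the 1,1-dimethylallyl isomer), or incomplete transmetalation followed by unselective alkylation by the aryllithium. The fallback sets out from 3 and returns at 7. The same lithiation and transmetalation are followed by allyl bromide, which has no regiochemical ambiguity, to give [4-allyl-3,5-bis(methoxymethoxy)phenoxy]triisopropylsilane F10. Cross-metathesis with excess 2-methylbut-2-ene and the second-generation Grubbs catalyst then turns the allyl into the prenyl group.

Step 9. What may go wrong is acid-catalysed addition of the C5 or C7 hydroxyl to a neighbouring prenyl alkene (chroman formation) before unmasking is complete, or slow methanolysis of the acetate that forces harsher conditions. The fallback sets out from 25 and returns at 26 and separates the two tasks under non-protic-acid conditions. Ammonium acetate in aqueous methanol at rt removes the aryl acetate and gives (S)-6,8-diprenylnaringenin 5,7-bis(methoxymethyl) ether F11. TMSOTf with 2,2'-bipyridyl in CH2Cl2 at 0 °C then converts the aryl acetals into silyl ethers, which water hydrolyses to 26.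

## Further compounds

F1 | step 8 | 1-[2-hydroxy-4,6-bis(methoxymethoxy)-3,5-bis(3-methylbut-2-en-1-yl)phenyl]ethanone | CC(C)=CCc1c(OCOC)c(CC=C(C)C)c(O)c(C(C)=O)c1OCOC
F2 | step 8 | (E)-3-(dimethylamino)-1-[2-hydroxy-4,6-bis(methoxymethoxy)-3,5-bis(3-methylbut-2-en-1-yl)phenyl]prop-2-en-1-one | CC(C)=CCc1c(OCOC)c(CC=C(C)C)c(O)c(C(=O)/C=C/N(C)C)c1OCOC
F3 | step 8 | 5,7-bis(methoxymethoxy)-6,8-bis(3-methylbut-2-en-1-yl)-4H-chromen-4-one | CC(C)=CCc1c(OCOC)c(CC=C(C)C)c2occc(=O)c2c1OCOC
F4 | step 7 | benzyl 3-(4-acetoxyphenyl)-3-oxopropanoate | CC(=O)Oc1ccc(cc1)C(=O)CC(=O)OCc1ccccc1
F5 | step 7 | benzyl (S)-3-(4-acetoxyphenyl)-3-hydroxypropanoate | CC(=O)Oc1ccc(cc1)[C@@H](O)CC(=O)OCc1ccccc1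
F6 | step 7 | (S)-3-(4-acetoxyphenyl)-3-hydroxypropanoic acid | CC(=O)Oc1ccc(cc1)[C@@H](O)CC(=O)O
F7 | step 5 | 3,5-bis(methoxymethoxy)-4-(3-methylbut-2-en-1-yl)phenyl N,N-diethylcarbamate | CCN(CC)C(=O)Oc1cc(OCOC)c(CC=C(C)C)c(OCOC)c1
F8 | step 5 | 3,5-bis(methoxymethoxy)-4-(3-methylbut-2-en-1-yl)-2-(trimethylsilyl)phenyl N,N-diethylcarbamate | CCN(CC)C(=O)Oc1cc(OCOC)c(CC=C(C)C)c(OCOC)c1[Si](C)(C)C
F9 | step 5 | 3,5-bis(methoxymethoxy)-2,4-bis(3-methylbut-2-en-1-yl)-6-(trimethylsilyl)phenyl N,N-diethylcarbamate | CCN(CC)C(=O)Oc1c(CC=C(C)C)c(OCOC)c(CC=C(C)C)c(OCOC)c1[Si](C)(C)C
F10 | step 2 | [4-allyl-3,5-bis(methoxymethoxy)phenoxy]triisopropylsilane | C=CCc1c(OCOC)cc(O[Si](C(C)C)(C(C)C)C(C)C)cc1OCOC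
F11 | step 9 | (S)-6,8-diprenylnaringenin 5,7-bis(methoxymethyl) ether | CC(C)=CCc1c(OCOC)c(CC=C(C)C)c2c(c1OCOC)C(=O)C[C@@H](c1ccc(O)cc1)O2
A1 | alternative 1 | (S)-6,8-diprenylnaringenin 7,4'-bis(tert-butyldimethylsilyl) ether | CC(C)=CCc1c(O[Si](C)(C)C(C)(C)C)c(CC=C(C)C)c2c(c1O)C(=O)C[C@@H](c1ccc(O[Si](C)(C)C(C)(C)C)cc1)O2
A2 | alternative 1 | (S)-6,8-diiodonaringenin 7,4'-bis(tert-butyldimethylsilyl) ether | Ic1c(O[Si](C)(C)C(C)(C)C)c(I)c2c(c1O)C(=O)C[C@@H](c1ccc(O[Si](C)(C)C(C)(C)C)cc1)O2
A3 | alternative 1 | tributyl(3-methylbut-2-enyl)stannane | CCCC[Sn](CCCC)(CCCC)CC=C(C)C
A4 | alternative 1 | (S)-naringenin | O=C1C[C@@H](c2ccc(O)cc2)Oc2cc(O)cc(O)c21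
A5 | alternative 2 | (S)-6,8-diprenylnaringenin 5-[2-(trimethylsilyl)ethyl] 7,4'-bis(triisopropylsilyl) ether | CC(C)=CCc1c(O[Si](C(C)C)(C(C)C)C(C)C)c(CC=C(C)C)c2c(c1OCC[Si](C)(C)C)C(=O)C[C@@H](c1ccc(O[Si](C(C)C)(C(C)C)C(C)C)cc1)O2
A6 | alternative 2 | (S)-1-[(5-methylhex-4-en-1-yn-1-yl)oxy]-1-[4-(triisopropylsilyloxy)phenyl]-5-[2-(trimethylsilyl)ethoxy]pent-4-yn-3-one | CC(C)=CCC#CO[C@@H](CC(=O)C#COCC[Si](C)(C)C)c1ccc(O[Si](C(C)C)(C(C)C)C(C)C)cc1
A7 | alternative 2 | triisopropyl[(5-methylhex-4-en-1-yn-1-yl)oxy]silane | CC(C)=CCC#CO[Si](C(C)C)(C(C)C)C(C)C
A8 | alternative 3 | (S)-6,8-diprenylnaringenin 7,4'-bis(triisopropylsilyl) ether | CC(C)=CCc1c(O[Si](C(C)C)(C(C)C)C(C)C)c(CC=C(C)C)c2c(c1O)C(=O)C[C@@H](c1ccc(O[Si](C(C)C)(C(C)C)C(C)C)cc1)O2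
A9 | alternative 3 | (S)-6-(2-diazo-5-methylhex-4-enoyl)-2-[4-(triisopropylsilyloxy)phenyl]-2,3-dihydro-4H-pyran-4-one | CC(C)=CCC(=[N+]=[N-])C(=O)C1=CC(=O)C[C@@H](c2ccc(O[Si](C(C)C)(C(C)C)C(C)C)cc2)O1
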